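**Retrosynthetic overview**
1. The target comes from its tribenzyl derivative (benzyl ester and two benzyl ethers) by one final hydrogenolysis, which leaves both acetates intact.
2. Key disconnection, C1'–O: the C1' acetoxymethyl group and the C2' stereocentre come from a 1,1-disubstituted alkene by catalyst-controlled anti-Markovnikov hydroacetoxylation. The other acetoxymethyl stereocentre (C6') is bought with its C–O bond in place, as (S)-3-bromo-2-methylpropan-1-ol.
3. Side chain: C4'–C5' by alkyl–alkyl Negishi coupling, and C3'–C4' by a formaldehyde ene reaction on an isopropenyl group.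
4. Arene: the catechol-carboxylate ring comes from a 2-pyranone and a tris(silyloxy)ethene by inverse-demand Diels–Alder reaction with loss of CO2. The pyranone comes from the kinetic enolate of trans-dihydrocarvone.
5. Ring order: the cyclohexane comes from (R)-carvone, then the 2-pyranone is built, then the benzene ring.

Assumption: locants follow 5,6,7,8-tetrahydronaphthalene-2-carboxylic acid (C5 = CHMe, C8 = CH bearing the chain), with C1'–C7' for the heptyl chain. The target is then (5R,8S,2'S,6'R).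

**Step 1**
Reactants: 1 (R)-(−)-carvone
Product: 2 (2R,5R)-2-methyl-5-(prop-1-en-2-yl)cyclohexan-1-one (trans-dihydrocarvone)
Conditions: ene-reductase (OYE2), NADP+ (cat.), D-glucose, GDH, KPi buffer pH 7, 30 °C
Reagents that add atoms: none
Why: In this Old-Yellow-Enzyme conjugate reduction, flavin hydride adds to C3 and a tyrosine protonates C2 from the opposite face, which sets C2 as R (trans, >95% de) without touching the isopropenyl group, while C5 comes from the chiral pool.

**Step 2**
Reactants: 2 trans-dihydrocarvone; 3 dimethyl 2-(methoxymethylidene)propanedioate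
Product: 6 methyl (5S,8R)-8-methyl-2-oxo-5-(prop-1-en-2-yl)-5,6,7,8-tetrahydro-2H-chromene-3-carboxylate, via lithium enolate 4 (not isolated), via alkylidenemalonate 5 (not isolated)
Conditions: LDA, THF, −78 °C; 3, −78 °C → rt; aq HCl
Reagents that add atoms: none
Why: This is a 2-pyranone annulation in which kinetic deprotonation at the CH2 side, addition–elimination on 3 and O-acylation of the resulting dienolate close the lactone, and the α-methyl and isopropenyl stereocentres are never deprotonated.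

**Step 3**
Reactants: 6 pyranone ester; 7 tris(trimethylsilyloxy)ethene
Product: 9 (5R,8S)-3,4-dihydroxy-5-methyl-8-(prop-1-en-2-yl)-5,6,7,8-tetrahydronaphthalene-2-carboxylic acid, via bis-silyl ether 8 (not isolated)
Conditions: 7 (3 equiv), mesitylene, 140 °C; then KOH, MeOH–H2O, reflux (Ar); HCl
Reagents that add atoms: potassium hydroxide, [K+].[OH-]
Why: Proposed new method: an inverse-electron-demand Diels–Alder catechol annulation with a tris-silyl ketene acetal, in which the nucleophilic CH(OSiMe3) terminus of 7 bonds to C8a and the acetal carbon to C3 of the ester-activated pyranone, the bridged lactone extrudes CO2 and the dihydroarene loses Me3SiOH to give 8 with both ring oxygens in hydrolysable form (KOH then also cleaves the methyl ester); the closest known reaction type is the same cycloaddition/CO2 extrusion of 3-alkoxycarbonyl-2-pyranones with 1,1-dimethoxy- and 1,1,2-trimethoxyethene, and no stereocentre is made or touched.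

**Step 4**
Reactants: 9 dihydroxy acid
Product: 10 benzyl (5R,8S)-3,4-bis(benzyloxy)-5-methyl-8-(prop-1-en-2-yl)-5,6,7,8-tetrahydronaphthalene-2-carboxylate
Conditions: BnBr (3.6 equiv), K2CO3, Bu4NI (cat.), DMF, 60 °C
Reagents that add atoms: benzyl bromide, BrCc1ccccc1
Why: Williamson-type O-alkylation of the carboxylate and both phenoxides masks all three acidic groups with one protecting group that a single neutral step can remove later.

**Step 5**
Reactants: 10 tribenzyl isopropenyl compound
Product: 11 benzyl (5R,8S)-3,4-bis(benzyloxy)-8-(4-hydroxybut-1-en-2-yl)-5-methyl-5,6,7,8-tetrahydronaphthalene-2-carboxylate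
Conditions: (CH2O)n, Me2AlCl, CH2Cl2, −78 → 0 °C
Reagents that add atoms: paraformaldehyde (as formaldehyde), C=O
Why: In this Lewis-acid-promoted carbonyl-ene reaction the terminal =CH2 bonds to formaldehyde and a methyl hydrogen is transferred (as with limonene), which regenerates a 1,1-disubstituted alkene, while Me2AlCl scavenges protons so C8 is not ionised.

**Step 6**
Reactants: 11 homoallylic alcohol
Product: 12 benzyl (5R,8S)-3,4-bis(benzyloxy)-8-(4-iodobut-1-en-2-yl)-5-methyl-5,6,7,8-tetrahydronaphthalene-2-carboxylate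
Conditions: I2, PPh3, imidazole, CH2Cl2, 0 °C → rt
Reagents that add atoms: iodine, II
Why: The Appel reaction converts the primary alcohol to the iodide by SN2 displacement under neutral conditions that spare the esters, the ethers and the alkene.

**Step 7**
Reactants: 13 (S)-3-bromo-2-methylpropan-1-ol
Product: 14 (S)-3-bromo-2-methylpropyl acetate
Conditions: Ac2O, pyridine, DMAP (cat.), CH2Cl2, 0 °C → rt
Reagents that add atoms: acetic anhydride, CC(=O)OC(C)=O
Why: O-Acetylation installs the C7' acetate of the target on the purchased stereocentre (the later C6'), which is not involved in the reaction.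

**Step 8**
Reactants: 12 homoallylic iodide; 14 bromo acetate
Product: 16 benzyl (5R,8S)-8-[(6R)-7-acetoxy-6-methylhept-1-en-2-yl]-3,4-bis(benzyloxy)-5-methyl-5,6,7,8-tetrahydronaphthalene-2-carboxylate, via alkylzinc bromide 15 (not isolated)
Conditions: 14, Zn, LiCl, THF, 50 °C; then 12, Ni(acac)2 (10 mol %), 4-fluorostyrene (20 mol %), Bu4NI, THF–NMP, −20 → 0 °C
Reagents that add atoms: zinc, [Zn] (held only in 15)
Why: In this alkyl–alkyl Negishi coupling the γ-acetoxyalkylzinc reagent is stable and ester-tolerant, the electron-poor styrene speeds reductive elimination over β-hydride loss, and the stereocentre β to zinc is untouched (its descriptor changes from S to R only by priority).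

**Step 9**
Reactants: 16 1,1-disubstituted alkene
Product: 19 benzyl (5R,8S)-8-[(2S,6R)-1,7-diacetoxy-6-methylheptan-2-yl]-3,4-bis(benzyloxy)-5-methyl-5,6,7,8-tetrahydronaphthalene-2-carboxylate, via pinacol boronate 17 (not isolated), via borate ester 18 (not isolated)
Conditions: CuCl (5 mol %), (R)-DTBM-SEGPHOS (5.5 mol %), KOt-Bu (10 mol %), HBpin, toluene, 40 °C; then Me3NO, THF, 60 °C; then Ac2O, Et3N, DMAP, rt
Reagents that add atoms: pinacolborane, [H]B1OC(C)(C)C(C)(C)O1 (boron held only in 17 and 18); trimethylamine N-oxide, C[N+](C)(C)[O-]; acetic anhydride, CC(=O)OC(C)=O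
Why: Proposed new method: a one-flask net anti-Markovnikov hydroacetoxylation in which irreversible ligand-controlled syn-hydrocupration (Cu to C1', H to C2', with the bulky tetralinyl group in the open quadrant of the bisphosphine) sets C2' as S, σ-bond metathesis with HBpin gives 17, an amine-oxide-triggered 1,2-shift from boron to oxygen forms the C1'–O bond without touching C2', and DMAP/Ac2O acylates borate 18 directly; the closest known reaction types are CuH/bisphosphine hydroboration and hydroamination of methyl/sec-alkyl 1,1-disubstituted alkenes such as limonene, which have not been shown for an n-alkyl/sec-benzylic pair nor telescoped to the acetate.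

**Step 10**
Reactants: 19 tribenzyl diacetate
Product: 20 (5R,8S)-8-[(2S,6R)-1,7-diacetoxy-6-methylheptan-2-yl]-3,4-dihydroxy-5-methyl-5,6,7,8-tetrahydronaphthalene-2-carboxylic acid (target)
Conditions: H2 (1 atm), 10% Pd/C, EtOAc–EtOH, rt
Reagents that add atoms: none
Why: Neutral catalytic hydrogenolysis cleaves the three O-benzyl bonds, and the alkyl acetates, the arene and all four stereocentres are inert now that no alkene is left.

**Compound list**
1 | (R)-(−)-carvone | CC1=CC[C@H](CC1=O)C(C)=C | starting material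
2 | (2R,5R)-2-methyl-5-(prop-1-en-2-yl)cyclohexan-1-one | C[C@@H]1CC[C@H](CC1=O)C(C)=C | intermediate
3 | dimethyl 2-(methoxymethylidene)propanedioate | COC=C(C(=O)OC)C(=O)OC | starting material
4 | lithium (3R,6R)-6-methyl-3-(prop-1-en-2-yl)cyclohex-1-en-1-olate (not isolated) | C[C@@H]1CC[C@H](C=C1O[Li])C(C)=C | intermediate
5 | dimethyl 2-{[(3R,6R)-3-methyl-2-oxo-6-(prop-1-en-2-yl)cyclohexyl]methylidene}propanedioate (not isolated) | C[C@@H]1CC[C@H](C(C=C(C(=O)OC)C(=O)OC)C1=O)C(C)=C | intermediate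
6 | methyl (5S,8R)-8-methyl-2-oxo-5-(prop-1-en-2-yl)-5,6,7,8-tetrahydro-2H-chromene-3-carboxylate | O=C1OC2=C(C=C1C(=O)OC)[C@H](C(C)=C)CC[C@H]2C | intermediate
7 | tris(trimethylsilyloxy)ethene | C[Si](C)(C)OC=C(O[Si](C)(C)C)O[Si](C)(C)C | starting material
8 | methyl (5R,8S)-5-methyl-8-(prop-1-en-2-yl)-3,4-bis(trimethylsilyloxy)-5,6,7,8-tetrahydronaphthalene-2-carboxylate (not isolated) | CC(=C)[C@@H]1CC[C@@H](C)c2c1cc(C(=O)OC)c(O[Si](C)(C)C)c2O[Si](C)(C)C | intermediate
9 | (5R,8S)-3,4-dihydroxy-5-methyl-8-(prop-1-en-2-yl)-5,6,7,8-tetrahydronaphthalene-2-carboxylic acid | CC(=C)[C@@H]1CC[C@@H](C)c2c1cc(C(=O)O)c(O)c2O | intermediate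
10 | benzyl (5R,8S)-3,4-bis(benzyloxy)-5-methyl-8-(prop-1-en-2-yl)-5,6,7,8-tetrahydronaphthalene-2-carboxylate | CC(=C)[C@@H]1CC[C@@H](C)c2c1cc(C(=O)OCc3ccccc3)c(OCc3ccccc3)c2OCc3ccccc3 | intermediate
11 | benzyl (5R,8S)-3,4-bis(benzyloxy)-8-(4-hydroxybut-1-en-2-yl)-5-methyl-5,6,7,8-tetrahydronaphthalene-2-carboxylate | OCCC(=C)[C@@H]1CC[C@@H](C)c2c1cc(C(=O)OCc3ccccc3)c(OCc3ccccc3)c2OCc3ccccc3 | intermediate
12 | benzyl (5R,8S)-3,4-bis(benzyloxy)-8-(4-iodobut-1-en-2-yl)-5-methyl-5,6,7,8-tetrahydronaphthalene-2-carboxylate | ICCC(=C)[C@@H]1CC[C@@H](C)c2c1cc(C(=O)OCc3ccccc3)c(OCc3ccccc3)c2OCc3ccccc3 | intermediate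
13 | (S)-3-bromo-2-methylpropan-1-ol | OC[C@H](C)CBr | starting material
14 | (S)-3-bromo-2-methylpropyl acetate | CC(=O)OC[C@H](C)CBr | intermediate
15 | [(S)-3-acetoxy-2-methylpropyl]zinc bromide (not isolated) | CC(=O)OC[C@H](C)C[Zn]Br | intermediate
16 | benzyl (5R,8S)-8-[(6R)-7-acetoxy-6-methylhept-1-en-2-yl]-3,4-bis(benzyloxy)-5-methyl-5,6,7,8-tetrahydronaphthalene-2-carboxylate | CC(=O)OC[C@H](C)CCCC(=C)[C@@H]1CC[C@@H](C)c2c1cc(C(=O)OCc3ccccc3)c(OCc3ccccc3)c2OCc3ccccc3 | intermediate
17 | benzyl (5R,8S)-8-[(2S,6R)-7-acetoxy-6-methyl-1-(4,4,5,5-tetramethyl-1,3,2-dioxaborolan-2-yl)heptan-2-yl]-3,4-bis(benzyloxy)-5-methyl-5,6,7,8-tetrahydronaphthalene-2-carboxylate (not isolated) | CC(=O)OC[C@H](C)CCC[C@H](CB1OC(C)(C)C(C)(C)O1)[C@@H]2CC[C@@H](C)c3c2cc(C(=O)OCc4ccccc4)c(OCc4ccccc4)c3OCc4ccccc4 | intermediate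
18 | benzyl (5R,8S)-8-{(2S,6R)-7-acetoxy-6-methyl-1-[(4,4,5,5-tetramethyl-1,3,2-dioxaborolan-2-yl)oxy]heptan-2-yl}-3,4-bis(benzyloxy)-5-methyl-5,6,7,8-tetrahydronaphthalene-2-carboxylate (not isolated) | CC(=O)OC[C@H](C)CCC[C@H](COB1OC(C)(C)C(C)(C)O1)[C@@H]2CC[C@@H](C)c3c2cc(C(=O)OCc4ccccc4)c(OCc4ccccc4)c3OCc4ccccc4 | intermediate
19 | benzyl (5R,8S)-8-[(2S,6R)-1,7-diacetoxy-6-methylheptan-2-yl]-3,4-bis(benzyloxy)-5-methyl-5,6,7,8-tetrahydronaphthalene-2-carboxylate | CC(=O)OC[C@H](C)CCC[C@H](COC(C)=O)[C@@H]1CC[C@@H](C)c2c1cc(C(=O)OCc3ccccc3)c(OCc3ccccc3)c2OCc3ccccc3 | intermediate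
20 | (5R,8S)-8-[(2S,6R)-1,7-diacetoxy-6-methylheptan-2-yl]-3,4-dihydroxy-5-methyl-5,6,7,8-tetrahydronaphthalene-2-carboxylic acid | CC(=O)OC[C@H](C)CCC[C@H](COC(C)=O)[C@@H]1CC[C@@H](C)c2c1cc(C(=O)O)c(O)c2O | target

**Total steps:** 10. **Longest linear sequence:** 9 (steps 1–6 and 8–10).

**Three steps most likely to fail**

**Step 9 (new).** The alkene carries two non-methyl alkyl groups, so hydrocupration may be slow and face selectivity lower than in the methyl/sec-alkyl cases. The ligand antipode needed for 2'S also has to be fixed by one test run; both antipodes are sold.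
- The fallback sets out from 16 and comes back at 19, and uses reagent-controlled hydroboration followed by an enzymatic filter.
- 9-BBN in THF gives the C2'-epimeric B-alkyl-9-borabicyclononane F5.
- NaBO3·4H2O then gives the C2'-epimeric primary alcohol F6.
- Burkholderia cepacia lipase with vinyl acetate in MTBE acetylates the 2'S epimer faster. This is the sense the empirical rule predicts for β-branched primary alcohols with large = tetralinyl and medium = chain.
- Acetate 19 is then separated on silica from the unreacted (2'R)-alcohol F7.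

**Step 3 (new).** Bond formation between the fully substituted C8a and the CH(OSiMe3) carbon is hindered, and the silyl ketene acetal may instead be consumed by silyl transfer.
- The fallback sets out from 6 and comes back at 9.
- Heating 6 with 1,1,2-trimethoxyethene in mesitylene at 150 °C, the established catechol-ether annulation, gives methyl (5R,8S)-3,4-dimethoxy-5-methyl-8-(prop-1-en-2-yl)-5,6,7,8-tetrahydronaphthalene-2-carboxylate F1.
- BCl3/Bu4NI in CH2Cl2 at −78 → 0 °C removes both aryl methyl groups without acid damage to the alkene and gives methyl (5R,8S)-3,4-dihydroxy-5-methyl-8-(prop-1-en-2-yl)-5,6,7,8-tetrahydronaphthalene-2-carboxylate F2.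
- Saponification of F2 with KOH gives 9.

**Step 8.** The homoallyl–nickel intermediate has allylic β-hydrogens and may collapse to the diene.
- The fallback makes that diene on purpose and reverses the roles of the partners. It sets out from 12 and comes back at 16.
- DBU in toluene gives benzyl (5R,8S)-3,4-bis(benzyloxy)-8-(buta-1,3-dien-2-yl)-5-methyl-5,6,7,8-tetrahydronaphthalene-2-carboxylate F3.
- 9-BBN adds to the terminal carbon of the vinyl group, as it does with myrcene, and gives the homoallyl-9-borabicyclononane F4.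
- An alkyl–alkyl Suzuki coupling of F4 with bromide 14 (Pd(OAc)2, PCy3, K3PO4·H2O, THF, rt) gives 16.

**Further compounds**
F1 | step 3 | methyl (5R,8S)-3,4-dimethoxy-5-methyl-8-(prop-1-en-2-yl)-5,6,7,8-tetrahydronaphthalene-2-carboxylate | CC(=C)[C@@H]1CC[C@@H](C)c2c1cc(C(=O)OC)c(OC)c2OC
F2 | step 3 | methyl (5R,8S)-3,4-dihydroxy-5-methyl-8-(prop-1-en-2-yl)-5,6,7,8-tetrahydronaphthalene-2-carboxylate | CC(=C)[C@@H]1CC[C@@H](C)c2c1cc(C(=O)OC)c(O)c2O
F3 | step 8 | benzyl (5R,8S)-3,4-bis(benzyloxy)-8-(buta-1,3-dien-2-yl)-5-methyl-5,6,7,8-tetrahydronaphthalene-2-carboxylate | C=CC(=C)[C@@H]1CC[C@@H](C)c2c1cc(C(=O)OCc3ccccc3)c(OCc3ccccc3)c2OCc3ccccc3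
F4 | step 8 | benzyl (5R,8S)-3,4-bis(benzyloxy)-8-[4-(9-borabicyclo[3.3.1]nonan-9-yl)but-1-en-2-yl]-5-methyl-5,6,7,8-tetrahydronaphthalene-2-carboxylate | C=C(CCB1C2CCCC1CCC2)[C@@H]3CC[C@@H](C)c4c3cc(C(=O)OCc5ccccc5)c(OCc5ccccc5)c4OCc5ccccc5
F5 | step 9 | benzyl (5R,8S)-8-[(6R)-7-acetoxy-1-(9-borabicyclo[3.3.1]nonan-9-yl)-6-methylheptan-2-yl]-3,4-bis(benzyloxy)-5-methyl-5,6,7,8-tetrahydronaphthalene-2-carboxylate (C2' epimers) | CC(=O)OC[C@H](C)CCCC(CB1C2CCCC1CCC2)[C@@H]3CC[C@@H](C)c4c3cc(C(=O)OCc5ccccc5)c(OCc5ccccc5)c4OCc5ccccc5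
F6 | step 9 | benzyl (5R,8S)-8-[(6R)-7-acetoxy-1-hydroxy-6-methylheptan-2-yl]-3,4-bis(benzyloxy)-5-methyl-5,6,7,8-tetrahydronaphthalene-2-carboxylate (C2' epimers) | CC(=O)OC[C@H](C)CCCC(CO)[C@@H]1CC[C@@H](C)c2c1cc(C(=O)OCc3ccccc3)c(OCc3ccccc3)c2OCc3ccccc3
F7 | step 9 | benzyl (5R,8S)-8-[(2R,6R)-7-acetoxy-1-hydroxy-6-methylheptan-2-yl]-3,4-bis(benzyloxy)-5-methyl-5,6,7,8-tetrahydronaphthalene-2-carboxylate | CC(=O)OC[C@H](C)CCC[C@@H](CO)[C@@H]1CC[C@@H](C)c2c1cc(C(=O)OCc3ccccc3)c(OCc3ccccc3)c2OCc3ccccc3
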